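The six-membered tetramethyl-dione ring (C=C(O)–CMe2–C(=O)–CMe2–C(=O)) is read as dimethylketene dimer, 2,2,4,4-tetramethylcyclobutane-1,3-dione, with two carbons inserted into one C(=O)–CMe2 bond; these two carbons are the enol-ether C=C that the carbocycle shares with the dihydropyran. The key step exploits this: an alkoxide-triggered retro-aldol/Claisen sequence expands a 3-hydroxycyclobutanone bearing an α-alkylidene ester into 2-isobutylidene syncarpic acid, whose O=C–C=C unit is trapped in the same flask by the strained C4=C5 alkene of (−)-β-caryophyllene in an oxa-Diels–Alder reaction, forming the pyran ring and three stereocentres. The precursor is a reductive-aldol adduct of the dione with an ynoate.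

Key step: step 2

Remark: ethyl 4-methylpent-2-ynoate is assumed to be a purchasable catalogue ynoate (otherwise one step from 3-methylbut-1-yne, n-BuLi and ethyl chloroformate). C1–C13 follow caryophyllane numbering and C1′ is the isopropyl-bearing carbon.

Step 1
Reactants: 1 2,2,4,4-tetramethylcyclobutane-1,3-dione; 2 ethyl 4-methylpent-2-ynoate
Product: 4 ethyl (2Z)-2-(1-hydroxy-2,2,4,4-tetramethyl-3-oxocyclobutyl)-4-methylpent-2-enoate, via vinylalane 3 (not isolated)
Conditions: DIBAL-H (1.0 equiv), NMO (1.1 equiv), THF, 0 °C; 2 (1.1 equiv), 0 °C; then 1 (1.5 equiv), 0 → 25 °C; 1 M HCl, 0 °C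
Reagents that add atoms: none
Why: Syn-hydroalumination of the ynoate by the DIBAL-H·NMO complex should place aluminium on the α-carbon, and the resulting α-aluminated acrylate should add to one of the two equivalent, strain-activated and non-enolisable carbonyl groups of excess 1 (reductive aldol giving a Morita–Baylis–Hillman-type adduct); no stereocentre arises because the carbinol carbon lies on the mirror plane of the ring, and the Z geometry from syn addition with retention is erased in step 2.

Step 2
Reactants: 4 ethyl (2Z)-2-(1-hydroxy-2,2,4,4-tetramethyl-3-oxocyclobutyl)-4-methylpent-2-enoate; 5 (−)-β-caryophyllene, (1R,4E,9S)-4,11,11-trimethyl-8-methylidenebicyclo[7.2.0]undec-4-ene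
Product: 9 myrtucommulone K, via ring-opened enolate 6 (not isolated), via alkylidene trione 7 (not isolated), via ethanol adduct 8 (not isolated)
Conditions: NaH (1.1 equiv), THF, 0 → 50 °C; then AcOH (1.5 equiv), 5 (1.5 equiv), PhMe, 80 °C
Reagents that add atoms: none
Why: Deprotonation should give the tertiary sodium alkoxide, whose strain-driven retro-aldol cleavage of a C(O)–CMe2 ring bond unmasks an isopropyl ketone enolate (6) that closes onto the ester carbonyl (Claisen/Dieckmann) with loss of ethoxide, so that the two acrylate carbons are inserted into the four-membered ring (4 → 6) to give alkylidene trione 7, which the liberated ethoxide should store as conjugate adduct 8 until acetic acid and heat release it for an inverse-electron-demand oxa-Diels–Alder reaction with the C4=C5 alkene of 5. The closest known reaction types are the alkoxide-mediated conversion of this same dione into hexamethylcyclohexane-1,3,5-trione through ester-enolate aldol, retro-Claisen and Claisen steps, and the Knoevenagel/oxa-Diels–Alder union of alkylidene syncarpic acids with β-caryophyllene. The carbocycle therefore arises by ring opening followed by 6-exo-trig acyl substitution (net two-carbon ring expansion), and the dihydropyran by a concerted, asynchronous [4+2] cycloaddition that is suprafacial on both partners. C4 and C5 are set together by syn addition to the E-alkene on its exposed outer face, which the C1/C9 ring fusion fixes through the planar chirality of the trans-cyclononene in the dominant β-type conformers (4R,5S), and C1′ (R) should follow from the approach in which the isopropyl group is outside and the C4 methyl, not the C3 methylene, lies under the oxadiene next to the gem-dimethyl carbon flanking the reacting carbonyl. The step needs closure at the ester carbonyl and not at the alkylidene carbon or at enolate oxygen, which should be secured because those closures are reversible while ethoxide loss leads to a vinylogous carboxylate sink; it also needs oxygen to bond to C4 of the endocyclic alkene, which the strain of the trans-trisubstituted double bond and its polarisation towards the tertiary carbon should secure. The alkene geometry of 4 is irrelevant because the two carbonyl groups flanking the alkylidene carbon of 7 are equivalent.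

Compound list
1 | 2,2,4,4-tetramethylcyclobutane-1,3-dione (dimethylketene dimer) | CC1(C)C(=O)C(C)(C)C1=O | starting material
2 | ethyl 4-methylpent-2-ynoate | CCOC(=O)C#CC(C)C | starting material
3 | ethyl (2E)-2-(diisobutylalumanyl)-4-methylpent-2-enoate (vinylalane; Al trans to isopropyl) | CCOC(=O)/C(=C\C(C)C)[Al](CC(C)C)CC(C)C | intermediate
4 | ethyl (2Z)-2-(1-hydroxy-2,2,4,4-tetramethyl-3-oxocyclobutyl)-4-methylpent-2-enoate (ester cis to isopropyl) | CCOC(=O)/C(=C\C(C)C)C1(O)C(C)(C)C(=O)C1(C)C | intermediate
5 | (−)-β-caryophyllene, (1R,4E,9S)-4,11,11-trimethyl-8-methylidenebicyclo[7.2.0]undec-4-ene | C=C1CC/C=C(\C)CC[C@@H]2[C@@H]1CC2(C)C | starting material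
6 | sodium enolate of ethyl (2Z)-4-methyl-2-(2,2,4-trimethyl-3-oxopentanoyl)pent-2-enoate (ring-opened enolate) | CCOC(=O)/C(=C\C(C)C)C(=O)C(C)(C)C([O-])=C(C)C.[Na+] | intermediate
7 | 4,4,6,6-tetramethyl-2-(2-methylpropylidene)cyclohexane-1,3,5-trione (isobutylidene syncarpic acid) | CC(C)C=C1C(=O)C(C)(C)C(=O)C(C)(C)C1=O | intermediate
8 | 2-(1-ethoxy-2-methylpropyl)-3-hydroxy-4,4,6,6-tetramethylcyclohex-2-ene-1,5-dione (racemic; formed as its sodium enolate) | CCOC(C(C)C)C1=C(O)C(C)(C)C(=O)C(C)(C)C1=O | intermediate
9 | myrtucommulone K: 3,4-dihydro-2H-pyran whose enol-ether C=C is C2=C3 of a 4,4,6,6-tetramethylcyclohex-2-ene-1,5-dione (oxygen on C3); C1′ (R) carries isopropyl; the pyran O and C1′ are bonded to C4 (R, methyl-bearing) and C5 (S) of the (1R,9S)-caryophyllane skeleton, 8(13)-methylene intact | C=C1CC[C@H]2[C@@H](C(C)C)C3=C(O[C@]2(C)CC[C@@H]2[C@@H]1CC2(C)C)C(C)(C)C(=O)C(C)(C)C3=O | target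

Total step count: 2
Longest linear sequence: 2 steps (1 → 4 → 9)

Steps most likely to fail. The route has only two steps, so the key step is entered once for each of its two independent stages.

1. Step 2, ring-expansion stage. The ring-opened enolate may add to the alkylidene carbon (intramolecular Michael closure) or be fragmented by ethoxide (retro-Claisen) faster than it acylates the ester, so that the trione ring is not reached. The fallback sets out from compound 1 and returns at compound 7. The lithium enolate of ethyl acetate (LDA, THF, −78 °C) is added to 1 to give ethyl 2-(1-hydroxy-2,2,4,4-tetramethyl-3-oxocyclobutyl)acetate F1. Sodium ethoxide in ethanol at reflux then performs the same retro-aldol opening on a substrate without a Michael acceptor, to the sodium enolate of ethyl 4,4,6-trimethyl-3,5-dioxoheptanoate F2, and Dieckmann closure followed by acidification gives syncarpic acid F3. Knoevenagel condensation of F3 with isobutyraldehyde (L-proline, toluene) in the presence of 5 forms 7 in situ, where the route is rejoined.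

2. Step 1. The α-aluminated acrylate may be too weak a nucleophile for the doubly neopentyl carbonyl group, so that simple protonolysis to the enoate takes over. The fallback sets out from compound 1 and returns at compound 7. Copper-catalysed carbomagnesiation of ethyl propiolate with isopropylmagnesium chloride (CuI·2LiCl cat., THF, −78 °C) gives the harder aldol donor ethyl (2Z)-2-(chloromagnesio)-4-methylpent-2-enoate F4. Its addition to 1 gives the geometric isomer ethyl (2E)-2-(1-hydroxy-2,2,4,4-tetramethyl-3-oxocyclobutyl)-4-methylpent-2-enoate F5. Under the conditions of step 2, F5 opens to the sodium enolate of ethyl (2E)-4-methyl-2-(2,2,4-trimethyl-3-oxopentanoyl)pent-2-enoate F6 and closes to 7, where the alkene geometry no longer exists.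

3. Step 2, cycloaddition stage. Approach with the ring methylene under the oxadiene, attack on the face exposed in the minor α-type conformer, or an ene reaction at the exocyclic methylene may erode the diastereoselectivity. The fallback sets out from compound 4 (step 2 is run unchanged) and returns at compound 7. The C1′ epimer of 9 F7 is separated from 9 by chromatography and heated in toluene in a sealed tube (150–180 °C) with fresh 5; retro-oxa-Diels–Alder cycloreversion should return it to 7 for a second pass.

Further compounds
F1 | step 2 | ethyl 2-(1-hydroxy-2,2,4,4-tetramethyl-3-oxocyclobutyl)acetate | CCOC(=O)CC1(O)C(C)(C)C(=O)C1(C)C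
F2 | step 2 | sodium enolate of ethyl 4,4,6-trimethyl-3,5-dioxoheptanoate | CCOC(=O)CC(=O)C(C)(C)C([O-])=C(C)C.[Na+]
F3 | step 2 | syncarpic acid (2,2,4,4-tetramethylcyclohexane-1,3,5-trione) | CC1(C)C(=O)CC(=O)C(C)(C)C1=O
F4 | step 1 | ethyl (2Z)-2-(chloromagnesio)-4-methylpent-2-enoate | CCOC(=O)/C(=C/C(C)C)[Mg]Cl
F5 | step 1 | ethyl (2E)-2-(1-hydroxy-2,2,4,4-tetramethyl-3-oxocyclobutyl)-4-methylpent-2-enoate | CCOC(=O)/C(=C/C(C)C)C1(O)C(C)(C)C(=O)C1(C)C
F6 | step 1 | sodium enolate of ethyl (2E)-4-methyl-2-(2,2,4-trimethyl-3-oxopentanoyl)pent-2-enoate | CCOC(=O)/C(=C/C(C)C)C(=O)C(C)(C)C([O-])=C(C)C.[Na+]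
F7 | step 2 | C1′ epimer of myrtucommulone K (1′S) | C=C1CC[C@H]2[C@H](C(C)C)C3=C(O[C@]2(C)CC[C@@H]2[C@@H]1CC2(C)C)C(C)(C)C(=O)C(C)(C)C3=O
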